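**Assumptions (one line each).** (i) Agecorynin G, 5,6,7-trimethoxy-2-(3-hydroxy-2,4,5-trimethoxyphenyl)chromen-4-one, has no stereocentres. The "single enantiomer" requirement is therefore trivial, and every intermediate is achiral. (ii) 1,2,4-Trimethoxybenzene lithiates at C3, the position flanked by two OMe groups.

## Retrosynthetic overview
1. Target ⇐ hydrogenolysis of the benzyl ether of flavone **12**; the 3'-OBn masks the only free phenol.
2. Flavone C2–C1' bond ⇐ **proposed new** decarboxylative oxidative Heck-type C2-arylation of 5,6,7-trimethoxychromone with an ortho-alkoxy benzoic acid. The pyranone ring is therefore formed before the aryl ring is attached.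
3. A ring and pyranone, in that order: 3,4,5-trimethoxyphenol → Friedel–Crafts acetylation → enaminone → chromone.
4. B-ring acid, in order: 1,2,4-trimethoxybenzene → bromination → Br/Li exchange and silylation (TMS blocks and masks C1') → C3 lithiation, borylation, oxidation → benzylation → ipso-iodination → Li/I exchange and CO2.

## Route

**Step 1**
Reactants: **1** 1,2,4-trimethoxybenzene
Product: **2** 1-bromo-2,4,5-trimethoxybenzene
Conditions: NBS, MeCN, 0 °C → rt
Reagents that add atoms: NBS, O=C1CCC(=O)N1Br
Why: Electrophilic aromatic bromination occurs para to the C2-OMe at the least hindered activated position (C5). No stereocentres are formed.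

**Step 2**
Reactants: **2**
Product: **3** trimethyl(2,4,5-trimethoxyphenyl)silane
Conditions: n-BuLi, THF, –78 °C, 30 min; then TMSCl, –78 °C → rt
Reagents that add atoms: TMSCl, C[Si](C)(C)Cl
Why: Bromine–lithium exchange followed by silylation converts the halide into a blocking group, which is later converted back to a halide at the same carbon.

**Step 3**
Reactants: **3**
Product: **4** 2,3,6-trimethoxy-5-(trimethylsilyl)phenol, i.e. 3-hydroxy-2,4,5-trimethoxyphenyl-TMS
Conditions: n-BuLi, THF, 0 °C; then B(OMe)3, –78 °C → rt; then 30% H2O2, 2 M NaOH, 0 °C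
Reagents that add atoms: B(OMe)3, COB(OC)OC (boron is lost); H2O2, OO (source of the new OH)
Why: Directed ortho-metalation occurs at C3, flanked by two OMe groups and far more acidic than C6 (next to TMS and one OMe). Borylation then oxidation gives the phenol (lithiation–borylation–oxidation).

**Step 4**
Reactants: **4**
Product: **5** (3-(benzyloxy)-2,4,5-trimethoxyphenyl)trimethylsilane
Conditions: BnBr, K2CO3, DMF, rt
Reagents that add atoms: BnBr, BrCc1ccccc1
Why: Williamson O-benzylation of the phenol gives a group that survives organolithium and oxidative conditions and is removable by hydrogenolysis.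

**Step 5**
Reactants: **5**
Product: **6** 3-(benzyloxy)-1-iodo-2,4,5-trimethoxybenzene
Conditions: ICl, CH2Cl2, –78 °C; Na2S2O3 work-up
Reagents that add atoms: ICl, ClI
Why: Ipso-iododesilylation (an aryl-silane SEAr, favoured by the β-silicon effect) places iodine exactly at the carbon that carried TMS, which avoids the C1'/C6' regiochemistry problem.

**Step 6**
Reactants: **6**
Product: **7** 3-(benzyloxy)-2,4,5-trimethoxybenzoic acid
Conditions: n-BuLi (1.05 equiv), THF, –78 °C, 30 min; excess solid CO2; then 1 M HCl
Reagents that add atoms: CO2, O=C=O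
Why: Iodine–lithium exchange followed by carboxylation of the aryllithium (Li/I exchange–CO2 quench) gives the acid with a fixed C1' position and one ortho-OMe, which helps decarboxylation.

**Step 7**
Reactants: **8** 3,4,5-trimethoxyphenol
Product: **9** 1-(2-hydroxy-4,5,6-trimethoxyphenyl)ethan-1-one
Conditions: AcOH, BF3·OEt2, 85 °C, 3 h
Reagents that add atoms: AcOH, CC(=O)O (acetyl group)
Why: BF3-promoted Friedel–Crafts/Hoesch-type acylation occurs ortho to OH. The molecule is symmetric, so only one regioisomer is possible, and the phenol–ketone hydrogen bond stabilises the product.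

**Step 8**
Reactants: **9**
Product: **10** (E)-3-(dimethylamino)-1-(2-hydroxy-4,5,6-trimethoxyphenyl)prop-2-en-1-one
Conditions: DMF-DMA, toluene, 100 °C, 6 h
Reagents that add atoms: DMF-DMA, CN(C)C(OC)OC (provides =CH–NMe2)
Why: Condensation of the methyl ketone with DMF-DMA gives the enaminone (one-carbon homologation).

**Step 9**
Reactants: **10**
Product: **11** 5,6,7-trimethoxy-4H-chromen-4-one
Conditions: conc. HCl (cat.–2 equiv), EtOH, 60 °C, 1 h
Reagents that add atoms: none
Why: Intramolecular conjugate addition of the phenol to the enaminone, then loss of Me2NH, closes the pyranone (Michael addition–elimination). The mild acid leaves the 5-OMe intact.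

**Step 10 (key bond-forming step)**
Reactants: **11** 5,6,7-trimethoxychromone (1 equiv); **7** 3-(benzyloxy)-2,4,5-trimethoxybenzoic acid (3 equiv)
Product: **12** 2-(3-(benzyloxy)-2,4,5-trimethoxyphenyl)-5,6,7-trimethoxy-4H-chromen-4-one
Conditions: Pd(TFA)2 (10 mol%), Ag2CO3 (2.5 equiv), DMSO/DMF (1:9), 4 Å MS, 120 °C, 24 h
Reagents that add atoms: none (the aryl group comes from reactant **7**; CO2 and H are lost)
Why: Proposed new method: Ag(I) carboxylate decarboxylation, assisted by the ortho/para alkoxy groups, gives an aryl–Ag(I) species that transmetalates to Pd(II). Syn-carbopalladation of the chromone C2=C3 bond places Ar on C2 (the β-carbon of the enone) and Pd on C3 as a Pd-enolate. Enolate epimerisation and β-H elimination of C2–H give the flavone, and Ag(I) reoxidises Pd(0) to Pd(II). The closest known reactions are the decarboxylative Heck reaction of ortho-substituted benzoic acids with acrylates and the oxidative Heck arylation of chromones with arylboronic acids. What is new is using an electron-rich tetra-oxygenated benzoic acid as the aryl donor on the chromone β-carbon. The product is sp2-only and achiral, so no stereocentre is involved. The extra equivalents of acid cover competing protodecarboxylation.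

**Step 11**
Reactants: **12**
Product: **13** Agecorynin G, 2-(3-hydroxy-2,4,5-trimethoxyphenyl)-5,6,7-trimethoxy-4H-chromen-4-one
Conditions: H2 (1 atm), 10% Pd/C, EtOAc/MeOH 1:1, rt, 1–2 h
Reagents that add atoms: none (H2 only)
Why: Hydrogenolysis of the benzyl ether releases the phenol and toluene. The flavone C2=C3 bond, the aryl methyl ethers and the C4 carbonyl are untouched under these mild, short conditions.

## Compound list
1 | 1,2,4-trimethoxybenzene | COc1ccc(OC)c(OC)c1 | starting material
2 | 1-bromo-2,4,5-trimethoxybenzene | Brc1cc(OC)c(OC)cc1OC | intermediate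
3 | trimethyl(2,4,5-trimethoxyphenyl)silane | C[Si](C)(C)c1cc(OC)c(OC)cc1OC | intermediate
4 | 2,3,6-trimethoxy-5-(trimethylsilyl)phenol | C[Si](C)(C)c1cc(OC)c(OC)c(O)c1OC | intermediate
5 | (3-(benzyloxy)-2,4,5-trimethoxyphenyl)trimethylsilane | C[Si](C)(C)c1cc(OC)c(OC)c(OCc2ccccc2)c1OC | intermediate
6 | 3-(benzyloxy)-1-iodo-2,4,5-trimethoxybenzene | COc1cc(I)c(OC)c(OCc2ccccc2)c1OC | intermediate
7 | 3-(benzyloxy)-2,4,5-trimethoxybenzoic acid | COc1cc(C(=O)O)c(OC)c(OCc2ccccc2)c1OC | intermediate
8 | 3,4,5-trimethoxyphenol | COc1cc(O)cc(OC)c1OC | starting material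
9 | 1-(2-hydroxy-4,5,6-trimethoxyphenyl)ethan-1-one | CC(=O)c1c(O)cc(OC)c(OC)c1OC | intermediate
10 | (E)-3-(dimethylamino)-1-(2-hydroxy-4,5,6-trimethoxyphenyl)prop-2-en-1-one | CN(C)/C=C/C(=O)c1c(O)cc(OC)c(OC)c1OC | intermediate
11 | 5,6,7-trimethoxy-4H-chromen-4-one | COc1cc2occc(=O)c2c(OC)c1OC | intermediate
12 | 2-(3-(benzyloxy)-2,4,5-trimethoxyphenyl)-5,6,7-trimethoxy-4H-chromen-4-one | COc1cc(-c2cc(=O)c3c(OC)c(OC)c(OC)cc3o2)c(OC)c(OCc2ccccc2)c1OC | intermediate
13 | Agecorynin G (achiral, no stereocentres) | COc1cc(-c2cc(=O)c3c(OC)c(OC)c(OC)cc3o2)c(OC)c(O)c1OC | target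

## Step count
- Total steps: 11.
- Longest linear sequence: 8 steps (1 → 2 → 3 → 4 → 5 → 6 → 7 → 12 → 13, with step 10 as the convergent coupling).
- The chromone branch is 3 steps (8 → 9 → 10 → 11).

## Three steps most likely to fail
1. **Step 10 (proposed new step).** Electron-rich acid **7** may protodecarboxylate faster than it transmetalates, and chromone is a poor Heck acceptor.
   Fallback (known chemistry, different approach): convert **7** to its acid chloride (oxalyl chloride, cat. DMF) and esterify the phenol of **9**. Carry out a Baker–Venkataraman rearrangement (KOH, pyridine) to the 1,3-diketone, then cyclodehydrate (cat. H2SO4, AcOH) to give **12**.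
2. **Step 3 (C3 lithiation, borylation, oxidation on the TMS arene).** Yield may be low, or lithiation at C6 may compete.
   Fallback: reorder the sequence. Oxygenate 1,2,4-trimethoxybenzene first (same lithiation–borylation–oxidation, no TMS present) and pivaloylate the phenol so it is a weak donor. Brominate with NBS, which should go to C1' because it is ortho and para to two OMe groups. Swap Piv for Bn, then do Br/Li exchange and CO2 quench to reach **7**.
3. **Step 7 (BF3/AcOH acylation of the trimethoxyphenol).** Partial demethylation or low conversion is possible.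
   Fallback: acetylate **8** to the aryl acetate (Ac2O, pyridine) and perform a BF3·OEt2 Fries rearrangement, or use a Houben–Hoesch acylation (MeCN, ZnCl2, HCl, then aqueous hydrolysis).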